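## Retrosynthetic overview
1. The key disconnection is the ester C–O bond between O-6 of the eudesmenol and the coumaroyl carbon. Unprotected p-coumaric acid enters as an active ester that transfers its acyl group through a ketene-type intermediate.
2. Eudesm-3-en-6β-ol comes from the β,γ-unsaturated 6-ketone. C-5 is set by kinetic protonation of the heteroannular dienolate and C-6 by hydride attack from the α-face. O-6 is the ketone oxygen of the starting monoterpene.
3. Ring A is the only ring that is made. It closes by 6-endo attack of a silyl enol ether on a pent-3-ynyl side chain, forming the C4–C5 bond with C3=C4 already in place.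
4. Quaternary C-10 comes from a copper-catalysed asymmetric conjugate addition to (S)-piperitone. (S)-Piperitone is made from (−)-menthone, which supplies ring B and C-7. The arene arrives with p-coumaric acid.

Assumption: L* is the N-mesityl-N'-(1-hydroxy-3,3-dimethylbutan-2-yl)imidazolinium hexafluorophosphate derived from tert-leucinol. The antipode used is the one that delivers the alkyl group to the face of C-3 anti to the isopropyl group of 3, and one control run fixes this choice.

## Route

Step 1
Reactants: 1 (−)-menthone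
Product: 3 (S)-(+)-piperitone, via trimethylsilyl enol ether 2 (not isolated)
Conditions: LiN(i-Pr)2, THF, −78 °C; Me3SiCl, −78 °C to rt; solvent switch; Pd(OAc)2 (10 mol %), O2 (1 atm), DMSO, 30 °C
Reagents that add atoms: none
Why: LiN(i-Pr)2 deprotonates only the unhindered CH2 next to the carbonyl and Saegusa–Ito oxidation (aerobic variant) of 2 places the double bond towards the methyl-bearing carbon, so C-2 of 1 is never enolised and its S configuration becomes C-6 of 3 (C-7 of the target).

Step 2
Reactants: 3 (S)-(+)-piperitone; 4 5-bromopent-2-yne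
Product: 7 tert-butyl(dimethyl){[(3S,6S)-3-methyl-3-(pent-3-yn-1-yl)-6-(propan-2-yl)cyclohex-1-en-1-yl]oxy}silane, via pent-3-ynylmagnesium bromide 5 (not isolated), via magnesium enolate 6 (not isolated)
Conditions: 4, Mg, Et2O, 35 °C; added over 1 h to 3, Cu(OTf)2 (3 mol %), L* (4 mol %), Et2O, −30 °C; then t-BuMe2SiOTf, −30 to 0 °C
Reagents that add atoms: tert-butyldimethylsilyl trifluoromethanesulfonate, CC(C)(C)[Si](C)(C)OS(=O)(=O)C(F)(F)F
Why: In this copper–NHC-catalysed asymmetric conjugate addition of a Grignard reagent to a β-methyl cyclic enone the catalyst delivers the chain anti to the isopropyl group and sets the quaternary centre (C-10), the remote and conformationally mobile C-6 substituent adds little bias, the minor C-3 epimer is a diastereomer removed on silica, and O-silylation fixes the regiodefined enolate without touching C-6.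

Step 3
Reactants: 7 silyl enol ether
Product: 8 (2S,4aR,8aS)-4a,8-dimethyl-2-(propan-2-yl)-3,4,4a,5,6,8a-hexahydronaphthalen-1(2H)-one (cis-fused eudesm-3-en-6-one)
Conditions: (Me4-t-BuXPhos)AuCl (3 mol %), AgSbF6 (3 mol %), MeOH (3 equiv), CH2Cl2, 25 °C
Reagents that add atoms: none
Why: In this gold-catalysed Conia-ene-type carbocyclisation of a silyl enol ether onto a tethered alkyne the very bulky biaryl phosphine favours 6-endo-dig over 5-exo-dig closure, C-5 attacks the methyl-bearing alkyne carbon from the face that carries the tether (cis fusion, reset in step 4), protodeauration leaves C3=C4, and the neutral medium leaves C-7 intact.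

Step 4
Reactants: 8 cis-fused eudesm-3-en-6-one
Product: 11 (1R,2S,4aR,8aR)-4a,8-dimethyl-2-(propan-2-yl)-1,2,3,4,4a,5,6,8a-octahydronaphthalen-1-ol (eudesm-3-en-6β-ol), via potassium dienolate 9 (not isolated), via trans-fused ketone 10 (not isolated)
Conditions: KN(SiMe3)2 (1.1 equiv), THF, −78 °C; AcOH (1.5 equiv), −78 to −20 °C; i-Bu2AlH (4 equiv), −78 °C; aq potassium sodium tartrate
Reagents that add atoms: none
Why: This is kinetic protonation of an extended enolate followed by substrate-controlled hydride reduction, in which the base removes only the doubly activated ring-fusion proton, the planar heteroannular dienolate 9 holds the angular methyl perpendicular on the β-face so AcOH protonates the α-carbon from the α-face (trans fusion, C-5), and i-Bu2AlH attacks 10 along the equatorial α-trajectory because the axial one is blocked by the 1,3-diaxial angular methyl, giving the axial 6β-alcohol (C-6).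

Step 5
Reactants: 12 (E)-p-coumaric acid
Product: 13 2,5-dioxopyrrolidin-1-yl (2E)-3-(4-hydroxyphenyl)prop-2-enoate
Conditions: N-hydroxysuccinimide, DCC, THF, 0 °C to rt
Reagents that add atoms: N-hydroxysuccinimide, O=C1CCC(=O)N1O
Why: In this carbodiimide (Steglich-type) activation the acidic N-hydroxysuccinimide intercepts the O-acylisourea much faster than the phenol does, so the crystalline active ester forms without phenol protection and with the E-alkene unchanged.

Step 6
Reactants: 11 eudesm-3-en-6β-ol; 13 N-succinimidyl p-coumarate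
Product: 15 (1R,2S,4aR,8aR)-4a,8-dimethyl-2-(propan-2-yl)-1,2,3,4,4a,5,6,8a-octahydronaphthalen-1-yl (2E)-3-(4-hydroxyphenyl)prop-2-enoate, via extended p-oxoketene 14 (not isolated)
Conditions: 11, DBU (3 equiv), THF (0.5 M), 50 °C; 13 (2 equiv) in THF added over 6 h; 12 h; then MeOH, 25 °C, 2 h
Reagents that add atoms: none
Why: Proposed new method: DBU deprotonates the free phenol of 13 and the phenoxide expels N-oxysuccinimide through the vinylogous π-system (E1cB) to give the neutral, sterically undemanding p-oxoketene 14, whose sp carbon is captured by the hindered axial 6β-OH with rearomatisation as driving force (the carbinol configuration is untouched and the s-trans ketene returns the E-alkene); O-aryl acylation of any phenoxide is reversible by the same E1cB path whereas the alkyl ester cannot ionise, so the mixture funnels to 15 and the MeOH chase unzips residual aryl esters; the closest known reaction types are the dissociative E1cB acyl transfer of activated 4-hydroxybenzoate and 4-hydroxycinnamate esters (so far seen only kinetically in hydrolysis) and the acylation of hindered alcohols by ketenes and acylketenes.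

## Compound list
1 | (−)-menthone, (2S,5R)-5-methyl-2-(propan-2-yl)cyclohexan-1-one | C[C@@H]1CC[C@@H](C(C)C)C(=O)C1 | starting material
2 | trimethyl{[(3R,6S)-3-methyl-6-(propan-2-yl)cyclohex-1-en-1-yl]oxy}silane | C[C@@H]1CC[C@@H](C(C)C)C(O[Si](C)(C)C)=C1 | intermediate
3 | (S)-(+)-piperitone, (6S)-3-methyl-6-(propan-2-yl)cyclohex-2-en-1-one | CC1=CC(=O)[C@H](C(C)C)CC1 | intermediate
4 | 5-bromopent-2-yne | CC#CCCBr | starting material
5 | pent-3-yn-1-ylmagnesium bromide | CC#CCC[Mg]Br | intermediate
6 | bromomagnesium (3S,6S)-3-methyl-3-(pent-3-yn-1-yl)-6-(propan-2-yl)cyclohex-1-en-1-olate | C[C@@]1(CCC#CC)CC[C@@H](C(C)C)C(O[Mg]Br)=C1 | intermediate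
7 | tert-butyl(dimethyl){[(3S,6S)-3-methyl-3-(pent-3-yn-1-yl)-6-(propan-2-yl)cyclohex-1-en-1-yl]oxy}silane | C[C@@]1(CCC#CC)CC[C@@H](C(C)C)C(O[Si](C)(C)C(C)(C)C)=C1 | intermediate
8 | (2S,4aR,8aS)-4a,8-dimethyl-2-(propan-2-yl)-3,4,4a,5,6,8a-hexahydronaphthalen-1(2H)-one | CC1=CCC[C@]2(C)CC[C@@H](C(C)C)C(=O)[C@H]12 | intermediate
9 | potassium (2S,4aR)-4a,8-dimethyl-2-(propan-2-yl)-2,3,4,4a,5,6-hexahydronaphthalen-1-olate | CC1=CCC[C@]2(C)CC[C@@H](C(C)C)C([O-])=C12.[K+] | intermediate
10 | (2S,4aR,8aR)-4a,8-dimethyl-2-(propan-2-yl)-3,4,4a,5,6,8a-hexahydronaphthalen-1(2H)-one | CC1=CCC[C@]2(C)CC[C@@H](C(C)C)C(=O)[C@@H]12 | intermediate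
11 | (1R,2S,4aR,8aR)-4a,8-dimethyl-2-(propan-2-yl)-1,2,3,4,4a,5,6,8a-octahydronaphthalen-1-ol | CC1=CCC[C@]2(C)CC[C@@H](C(C)C)[C@@H](O)[C@@H]12 | intermediate
12 | (E)-p-coumaric acid | O=C(O)/C=C/c1ccc(O)cc1 | starting material
13 | 2,5-dioxopyrrolidin-1-yl (2E)-3-(4-hydroxyphenyl)prop-2-enoate | O=C(/C=C/c1ccc(O)cc1)ON1C(=O)CCC1=O | intermediate
14 | 4-(3-oxoprop-2-en-1-ylidene)cyclohexa-2,5-dien-1-one | O=C=CC=C1C=CC(=O)C=C1 | intermediate
15 | eudesm-3-en-6β-yl (E)-p-coumarate (CNP0220414.1) | CC1=CCC[C@]2(C)CC[C@@H](C(C)C)[C@@H](OC(=O)/C=C/c3ccc(O)cc3)[C@@H]12 | target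

## Step count and risks
Total steps: 6. Longest linear sequence: 5 (steps 1, 2, 3, 4, 6).

**Step 6 (the new step).** The ketene may be consumed by phenoxides faster than by the hindered alcohol, or ionisation of 13 may be too slow. The fallback sets out from 11 and comes back at 15. It forms the C–O bond first and builds the cinnamate double bond afterwards, using known chemistry. Heating 11 with Meldrum's acid in toluene at 110 °C gives the malonic half-ester F9. Knoevenagel–Doebner condensation of F9 with 4-hydroxybenzaldehyde (pyridine, catalytic piperidine, 70 °C) then gives 15 directly, with the phenol free and the alkene E.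

**Step 3.** 5-exo-dig closure to a hydrindanone or methanolysis of the alkyne may compete. The fallback sets out from 3 and comes back at 9. It builds ring A by aldol condensation instead of alkyne activation.
- The Grignard reagent [3-(2-methyl-1,3-dioxolan-2-yl)propyl]magnesium chloride F4 is made from commercial 2-(3-chloropropyl)-2-methyl-1,3-dioxolane and Mg.
- F4 is added to 3 under the copper conditions of step 2, with an aqueous quench, to give the ketal ketone F5.
- 3 M HCl in THF at reflux unmasks the diketone F6, which closes and dehydrates to the conjugated enone F7.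
- These conditions epimerise C-7, so F7 must be separated from its C-2 epimer F8. F8 is recycled through the same acid.
- KOt-Bu in THF converts F7 into 9, and the route continues with the acetic acid quench of step 4.

**Step 2.** The catalyst may be too unselective or too slow on the 6-substituted enone, or the magnesium enolate may silylate poorly. The fallback sets out from 3 and 5 and comes back at 7. It gives up catalyst control and uses the resident stereocentre as the handle.
- CuBr·SMe2 (10 mol %), Me3SiCl and DMPU in THF at −78 °C add 5 to 3. This gives the trimethylsilyl enol ether F1 as a mixture of C-3 epimers.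
- Cold dilute citric acid cleaves F1 to the ketone F2 and its C-5 epimer F3.
- F2 and F3 are diastereomers because C-2 is enantiopure, so they are separated on silica.
- LiN(i-Pr)2 and t-BuMe2SiOTf at −78 °C convert F2 regioselectively into 7.

## Further compounds
F1 | step 2 | trimethyl{[(6S)-3-methyl-3-(pent-3-yn-1-yl)-6-(propan-2-yl)cyclohex-1-en-1-yl]oxy}silane, C-3 epimer mixture | CC#CCCC1(C)CC[C@@H](C(C)C)C(O[Si](C)(C)C)=C1
F2 | step 2 | (2S,5S)-5-methyl-5-(pent-3-yn-1-yl)-2-(propan-2-yl)cyclohexan-1-one | C[C@@]1(CCC#CC)CC[C@@H](C(C)C)C(=O)C1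
F3 | step 2 | (2S,5R)-5-methyl-5-(pent-3-yn-1-yl)-2-(propan-2-yl)cyclohexan-1-one | C[C@]1(CCC#CC)CC[C@@H](C(C)C)C(=O)C1
F4 | step 3 | [3-(2-methyl-1,3-dioxolan-2-yl)propyl]magnesium chloride | CC1(CCC[Mg]Cl)OCCO1
F5 | step 3 | (2S,5R)-5-methyl-5-[3-(2-methyl-1,3-dioxolan-2-yl)propyl]-2-(propan-2-yl)cyclohexan-1-one | C[C@@]1(CCCC2(C)OCCO2)CC[C@@H](C(C)C)C(=O)C1
F6 | step 3 | (2S,5R)-5-methyl-5-(4-oxopentyl)-2-(propan-2-yl)cyclohexan-1-one | C[C@@]1(CCCC(C)=O)CC[C@@H](C(C)C)C(=O)C1
F7 | step 3 | (2S,4aR)-4a,8-dimethyl-2-(propan-2-yl)-3,4,4a,5,6,7-hexahydronaphthalen-1(2H)-one | CC1=C2C(=O)[C@H](C(C)C)CC[C@@]2(C)CCC1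
F8 | step 3 | (2R,4aR)-4a,8-dimethyl-2-(propan-2-yl)-3,4,4a,5,6,7-hexahydronaphthalen-1(2H)-one | CC1=C2C(=O)[C@@H](C(C)C)CC[C@@]2(C)CCC1
F9 | step 6 | 3-{[(1R,2S,4aR,8aR)-4a,8-dimethyl-2-(propan-2-yl)-1,2,3,4,4a,5,6,8a-octahydronaphthalen-1-yl]oxy}-3-oxopropanoic acid | CC1=CCC[C@]2(C)CC[C@@H](C(C)C)[C@@H](OC(=O)CC(=O)O)[C@@H]12
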